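(The numbers belong to no real substance; what happens was integrated by code.)

3 questions stand below, and one ratio carries them.

G 10 mM (fed, over 4.0 s); D 7.00 mM; Z 10.0 mM; time 8.0 min

    G + 2 D → E (k1 = 3800 L² mol⁻² s⁻¹)
    G + D → G.D (k2 = 11 L mol⁻¹ s⁻¹)
    D + Z → D.Z (k3 = 12 L mol⁻¹ s⁻¹)

1. how much of the G has reacted by 8.0 min
2. how much G.D there is at 8.0 min, in percent of the G charged
3. how much E there is at 8.0 min, in percent of the G charged

Compare the two steps that use G at one moment. Divide the rate of the E step, 3800 L² mol⁻² s⁻¹ times cG times cD squared, by that of the G.D step, 11 L mol⁻¹ s⁻¹ times cG times cD. G cancels, so the feed of G over 4.0 s changes cG but not this ratio, which is cD over 2.89 mM, the crossover concentration of D, the cD at which E and G.D form equally fast.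

Now ask how the comparison drifts. In this flask D is the limiting reagent, with less D than G or Z, and the run is far longer than the half-life of D on the Z step, 0.096 min, so expect cD to fall through the crossover. It starts at 2.42 crossovers. The neighbour with 12 mM of D looks nearly the same but starts at 4.15, so more of its D is spent where E outruns G.D.

Put numbers on it: hold G and Z at their charges, crude as that is, and let D fall to nothing. With 3.03 mM as the working level and L the logarithm of one plus the starting cD over that level, here 1.20, G.D comes to the crossover times L over 2, or 1.73 mM. E comes to 1.69 mM. I commit to 34.2% converted, 17.3% G.D and 16.9% E, a ratio of E to G.D of 0.977.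

The forecast gives 29%, 16% and 13%, lower than mine, with “about 40% of D going to Z”, where my reckoning sends 27.0% of D there.

The flask gives 28.4% converted, 15.3% G.D and 13.0% E, below my reckoning. D stands at 0% by 4.00 min, and E has reached 13.0% by 0.400 min. Multiply the ratio of E to G.D by the crossover: the product is a reading of cD averaged over the G.D formed, 2.46 mM in this flask. The neighbour with 12 mM of D ends at 20.5% G.D and 28.1% E, which reads 3.96 mM.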